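The ratio ρ, the first-order constant for loss of target over the constant for its formation, can be read from the two earlier runs, and for two steps in series it gives a highest amount of target.

| flask | starting material | other conformer | protic impurity | temperature | remark | time |
|---|---|---|---|---|---|---|
| autumn | 0.70 M | 0.050 M | 0.50 M | 75 °C | run made earlier |  |
| midnight | 1.1 M | 0.050 M | 0.50 M | 86 °C | run made earlier |  |
| Friday's | 0.50 M | 0.0500 M | 0.500 M |  | at 70 °C until 1.0 h, from then on at 90 °C | 80 min |
| Monday's | 0.50 M | 0.0500 M | 0.500 M | 70 °C |  | 80 min |
| Thursday's | 0.50 M | 0.0500 M | 0.500 M | 90 °C |  | 80 min |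

| run | time / min | target / % | starting material / % |
|---|---|---|---|
| autumn | 4.00 | 1.4 | 97.0 |
| autumn | 8.00 | 2.5 | 97.2 |
| autumn | 20.0 | 3.1 | 95.1 |
| autumn | 50.0 | 9.3 | 90.0 |
| midnight | 2.00 | 1.2 | 97.4 |
| midnight | 4.00 | 1.9 | 96.9 |
| midnight | 10.0 | 6.3 | 93.7 |
| midnight | 25.0 | 13.7 | 84.1 |

(standard deviation of a reading: 0.5 percentage points)

- which flask leads in amount of target, in percent of the starting material and other conformer together charged ("all alike" within 1.5 percentage points) (Friday's / Monday's / Thursday's / all alike)
- how much target is there at the end, in percent of the starting material and other conformer together charged: Friday's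
- how much target is there at the end, in percent of the starting material and other conformer together charged: Monday's
- how much target is there at the end, in percent of the starting material and other conformer together charged: Thursday's

- in a conversion other conformer counts as not yet reacted

At the last readings, 0.7 percentage points of the autumn run and 2.2 points of the midnight run are neither starting material nor target. Call this loss L, the target P and the starting material a, all as fractions of the charge. If target grew about linearly, ρ = 2L/(−P ln a). That gives 1.43 at 75 °C and 1.85 at 86 °C. With a scatter of 0.5 points on each reading, these count as one reading, 1.64.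

For two steps in series with ρ fixed, P = (a − a^ρ)/(ρ − 1). Target crests at exposure x* = ln ρ/(ρ − 1) = 0.773, where x = −ln a. The crest height is the target ceiling 28.1%, which lies between 26.2% and 30.4% across the two readings.

First-order constants put Thursday's at an exposure of 0.71, near the crest, so this reckoning commits to about 28.1% there if ρ holds at 90 °C. The forecast stands higher for Thursday's, with 48% (28% to 60%); it gives 20.5% for Friday's and 8% for Monday's, and names Thursday's as leader; its line reads “Thursday: kt ≈ 0.71, about 50%”.

The flasks give 19.1% for Friday's, 8.89% for Monday's and 28.3% for Thursday's, so Thursday's leads.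

    other conformer → isomer of the product (k = 0.0500 min⁻¹, Ea = 101 kJ mol⁻¹)
    target → over-reaction product (k = 0.0150 min⁻¹, Ea = 104 kJ mol⁻¹)
    target ⇌ isomer of the product (K = 1.80, k = 4.10 × 10⁻⁴ min⁻¹, Ea = 116 kJ mol⁻¹, ΔH = −27.0 kJ mol⁻¹)
    other conformer + protic impurity → quenched substrate (k = 0.0120 L mol⁻¹ min⁻¹, Ea = 95.0 kJ mol⁻¹)
    starting material ⇌ other conformer (K = 0.00160, k = 0.00910 min⁻¹, Ea = 115 kJ mol⁻¹, ΔH = −47.0 kJ mol⁻¹)
    starting material + target → side product (k = 0.00170 L mol⁻¹ min⁻¹, Ea = 92.0 kJ mol⁻¹)
    starting material → target (k = 0.0100 min⁻¹, Ea = 106 kJ mol⁻¹)
    (constants at 90 °C)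

After 80.0 min, Thursday's holds 43.9% starting material, an exposure of 0.823. Monday's repeated at 95 °C goes further: its 26.6% starting material after 80.0 min means an exposure of 1.32, past the crest and past Thursday's. The series formula with the same ρ then puts target at 23.8%, under the ceiling of 28.1%. That hotter flask holds 24.8% target and 44.2% over-reaction product.

The earlier runs and the new flask were computed on assumed constants.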